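**Retrosynthetic overview**
- The target comes from global BBr3 demethylation of the permethyl 18-membered macrocycle, which is the last step.
- The macrocycle is closed last by an intramolecular hydroboration / B-alkyl Suzuki coupling of the ring A vinyl group with the ring D aryl bromide in a bromo-styrene. This forms the ring A–ring D CH2CH2 bridge.
- The bromo-styrene comes from an intermolecular hydroboration / B-alkyl Suzuki coupling of the ring C styrene (which carries the ring D ArBr) with the ring A–B styrene aryl iodide. ArI ≫ ArBr selectivity forms the ring B–ring C CH2CH2 bridge.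
- Both styrene fragments come from Chan–Lam O-arylation of isovanillin or 2-hydroxy-3,4-dimethoxybenzaldehyde with a halophenylboronic acid, followed by Wittig methylenation.
- Rings are joined in this order: the two diaryl ethers, then the B–C bibenzyl bridge, then the macrocycle. No stilbene is made or reduced.

Assumption: the target SMILES has no stereodescriptors and no stereocentres, and the bent p-phenylene ring is taken to flip freely, so no stereochemistry has to be set. The ring A phenol and the ring C catechol are carried as methyl ethers and released in the last step.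

---

**Step 1**
Reactants: 1 (isovanillin), 2 (4-iodophenylboronic acid)
Product: 3 (3-(4-iodophenoxy)-4-methoxybenzaldehyde)
Conditions: Cu(OAc)2 (1.5 equiv), pyridine, CH2Cl2, 4 Å MS, air, rt, 36 h
Reagents that add atoms: none (the aryl group comes from reactant 2)
Why: Chan–Lam O-arylation joins ring A to ring B and leaves the ArI and CHO untouched; no stereocentre is involved.

**Step 2**
Reactants: 3, 4 (methyltriphenylphosphonium bromide)
Product: 5 (1-ethenyl-3-(4-iodophenoxy)-4-methoxybenzene)
Conditions: 4, KOtBu, THF, 0 °C → rt, 2 h
Reagents that add atoms: 4, C[P+](c1ccccc1)(c1ccccc1)c1ccccc1.[Br-] (supplies the =CH2)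
Why: Wittig methylenation converts the ring A aldehyde into the vinyl group that becomes the A–D CH2CH2 bridge, and the aryl iodide is inert to the ylide.

**Step 3**
Reactants: 6 (2-hydroxy-3,4-dimethoxybenzaldehyde), 7 (3-bromophenylboronic acid)
Product: 8 (2-(3-bromophenoxy)-3,4-dimethoxybenzaldehyde)
Conditions: Cu(OAc)2 (1.5 equiv), Et3N/pyridine, CH2Cl2, 4 Å MS, air, rt, 48 h
Reagents that add atoms: none (the aryl group comes from reactant 7)
Why: Chan–Lam arylation of the salicylaldehyde phenol forms the ring C–ring D ether and keeps the ArBr; no stereocentre is involved.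

**Step 4**
Reactants: 8, 4
Product: 9 (1-bromo-3-[(6-ethenyl-2,3-dimethoxyphenyl)oxy]benzene)
Conditions: 4, KOtBu, THF, 0 °C → rt, 2 h
Reagents that add atoms: 4, C[P+](c1ccccc1)(c1ccccc1)c1ccccc1.[Br-] (supplies the =CH2)
Why: Wittig methylenation gives the ring C styrene that becomes the B–C CH2CH2 bridge, and the ArBr survives.

**Step 5**
Reactants: 9, 10 (9-BBN)
Product: 11 (primary alkyl-9-BBN derived from 9, kept in THF solution and used directly in Step 6)
Conditions: 10 (0.95 equiv), THF, 25 °C, 3 h
Reagents that add atoms: 10, B1C2CCCC1CCC2 (the 9-BBN unit is retained in 11 as the C–B bond)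
Why: Hydroboration of the unhindered terminal styrene by 9-BBN is strongly anti-Markovnikov and gives the terminal alkyl-9-BBN; the slight deficiency of 9-BBN leaves no B–H to hydroborate the vinyl group of 5 in the next step, and no stereocentre is formed.

**Step 6**
Reactants: 11, 5
Product: 12 (bromo-styrene with the B–C bibenzyl bridge formed)
Conditions: 5 (1.2 equiv), PdCl2(dppf) (5 mol%), 3 M aq K3PO4, THF, 25 °C, 16 h
Reagents that add atoms: none (the 9-BBN boron is lost after coupling)
Why: B-alkyl Suzuki–Miyaura coupling of the alkyl-9-BBN 11 with the aryl iodide of 5 forms the ring C–CH2CH2–ring B bond; at room temperature oxidative addition into ArI is much faster than into the ArBr of 11, and the new CH2CH2 bond creates no stereocentre.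

**Step 7**
Reactants: 12, 10 (9-BBN)
Product: 13 (primary alkyl-9-BBN derived from the ring A vinyl group of 12, kept in THF solution and used directly in Step 8)
Conditions: 10 (1.05 equiv), THF, 25 °C, 3 h
Reagents that add atoms: 10, B1C2CCCC1CCC2 (the 9-BBN unit is retained in 13 as the C–B bond)
Why: Hydroboration of the only alkene in 12 (the ring A styrene) gives the terminal alkyl-9-BBN; the ArBr and the aryl ethers are untouched, and no stereocentre is formed.

**Step 8**
Reactants: 13
Product: 14 (permethyl macrocycle, the trimethyl ether of the target)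
Conditions: 13 added by syringe pump over 12 h (final ≈2 mM) to PdCl2(dppf) (15 mol%), 3 M aq K3PO4, THF, 65 °C, then 4 h
Reagents that add atoms: none (the 9-BBN boron is lost after coupling)
Why: Proposed new method: intramolecular B-alkyl Suzuki closure of this strained, p-phenylene-containing bis(diaryl ether) 18-membered ring, in which the large dppf bite angle favours reductive elimination of the Ar–Pd–CH2CH2Ar′ intermediate over β-H elimination and high dilution favours cyclisation over oligomerisation; the closest known reaction type is the intramolecular alkyl-9-BBN Suzuki macrocyclisation used for macrolides, and no stereocentre is formed.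

**Step 9**
Reactants: 14, 15 (BBr3)
Product: 16 (marchantin H: ring A phenol, ring C catechol)
Conditions: 15 (6 equiv), CH2Cl2, −78 °C → rt, 12 h; quench MeOH, then aq NaHCO3
Reagents that add atoms: none (BBr3 is not retained; the O–H groups form on work-up)
Why: BBr3 demethylation cleaves the three aryl methyl ethers, whereas the diaryl ethers and the CH2CH2 bridges survive, and no stereocentre is touched.

---

**Compound list**

| No. | Name | SMILES | Role |
|---|---|---|---|
| 1 | isovanillin (3-hydroxy-4-methoxybenzaldehyde) | COc1ccc(C=O)cc1O | starting material |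
| 2 | 4-iodophenylboronic acid | OB(O)c1ccc(I)cc1 | starting material |
| 3 | 3-(4-iodophenoxy)-4-methoxybenzaldehyde | COc1ccc(C=O)cc1Oc1ccc(I)cc1 | intermediate |
| 4 | methyltriphenylphosphonium bromide | C[P+](c1ccccc1)(c1ccccc1)c1ccccc1.[Br-] | starting material (reagent) |
| 5 | 1-ethenyl-3-(4-iodophenoxy)-4-methoxybenzene | COc1ccc(C=C)cc1Oc1ccc(I)cc1 | intermediate |
| 6 | 2-hydroxy-3,4-dimethoxybenzaldehyde | COc1ccc(C=O)c(O)c1OC | starting material |
| 7 | 3-bromophenylboronic acid | OB(O)c1cccc(Br)c1 | starting material |
| 8 | 2-(3-bromophenoxy)-3,4-dimethoxybenzaldehyde | COc1ccc(C=O)c(Oc2cccc(Br)c2)c1OC | intermediate |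
| 9 | 1-bromo-3-[(6-ethenyl-2,3-dimethoxyphenyl)oxy]benzene | COc1ccc(C=C)c(Oc2cccc(Br)c2)c1OC | intermediate |
| 10 | 9-BBN (9-borabicyclo[3.3.1]nonane) | B1C2CCCC1CCC2 | starting material (reagent) |
| 11 | alkyl-9-BBN from 9 (made in Step 5, used in solution) | COc1ccc(CCB2C3CCCC2CCC3)c(Oc2cccc(Br)c2)c1OC | intermediate |
| 12 | bromo-styrene with B–C bibenzyl bridge | COc1ccc(C=C)cc1Oc1ccc(CCc2ccc(OC)c(OC)c2Oc2cccc(Br)c2)cc1 | intermediate |
| 13 | alkyl-9-BBN from 12 (made in Step 7, used in solution) | COc1ccc(CCB2C3CCCC2CCC3)cc1Oc1ccc(CCc2ccc(OC)c(OC)c2Oc2cccc(Br)c2)cc1 | intermediate |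
| 14 | permethyl macrocycle (trimethyl ether of target) | COc1ccc2cc1Oc1ccc(cc1)CCc1ccc(OC)c(OC)c1Oc1cccc(c1)CC2 | intermediate |
| 15 | boron tribromide | BrB(Br)Br | starting material (reagent) |
| 16 | marchantin H (no stereocentres in the given SMILES) | Oc1ccc2cc1Oc1ccc(cc1)CCc1ccc(O)c(O)c1Oc1cccc(c1)CC2 | target |

**Totals:** 9 steps in total. The longest linear sequence is 7 steps: 6 → 8 → 9 → 11 → 12 → 13 → 14 → 16 (Steps 3–9). The branch 1 → 3 → 5 joins at Step 6.

**Three steps most likely to fail**
1. **Step 8 (macrocyclisation).** The 18-membered ring contains a strained p-phenylene, so oligomers, protodeboronation or hydrodebromination may dominate.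
   Fallback: vinylate the ArBr of 12 (potassium vinyltrifluoroborate, PdCl2(dppf)) and close the ring by ring-closing metathesis (Hoveyda–Grubbs II, 5 mM, toluene, 80 °C). Then hydrogenate the stilbene (H2, Pd/C) and demethylate with BBr3.
2. **Step 6 (ArI vs ArBr chemoselectivity, with the free styrene of 5 present).** Oligomerisation through the ArBr of 11, or Heck side reactions of the vinyl group of 5, may compete.
   Fallback: hydrozirconate 9 (Cp2ZrHCl), transmetalate to zinc (ZnCl2), and do a Negishi coupling with 5 (Pd(PPh3)4, rt). Organozinc coupling is strongly ArI-selective, and it replaces the boron chemistry with a different organometallic coupling.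
3. **Step 3 (Chan–Lam on the hindered, electron-rich salicylaldehyde 6).** Low conversion or aldehyde side reactions are possible.
   Fallback: metal-free O-arylation of the phenoxide of 6 with a (3-bromophenyl)(mesityl)iodonium salt (base, toluene), which transfers the less hindered aryl group.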